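The 3(2H)-furanone (O, C10, C1, C2, C3; germacrane numbering) is the cyclodehydrated form of a 10-hydroxy-1,3-diketone, and a 3,5-disubstituted isoxazole is that diketone in rigid, masked form. The route therefore locks C1–C2–C3 into an isoxazole (O on C1, N on C3), closes the ten-membered carbocycle around it by a chromium-mediated allylation (C6–C7) that also delivers the α-methylene lactone, and attaches the epoxy ester. The last step is a one-pot ring switch on this bridged isoxazolophane: Mo(CO)6 cuts the N–O bond, then acid lets the C10 oxygen add across the ring to C3 with loss of ammonia. It exploits the 1,3-dioxygenated C1–C2–C3 unit beside the tertiary C10–O.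

Key step: step 15

Remark: germacrane numbering is used (C1 furanone C=O, C2 furanone CH, C3 furanone C–O, C4=C5 the Z-alkene, C6 acyloxy carbon, C7, C8 lactone carbinol, C9 CH2, C10 methyl-bearing quaternary carbon, C11–C13 the methylene lactone); 1, 4, 10 and 21 are taken as purchasable, and the C=N geometry of 12–15 is left open because it is lost in nitrile oxide 16.

Step 1
Reactants: 1 (E)-3-methylpent-2-en-4-yn-1-ol
Product: 2 [(2S,3S)-3-ethynyl-3-methyloxiran-2-yl]methanol
Conditions: Ti(OiPr)4 (10 mol %), L-(+)-diethyl tartrate (12 mol %), t-BuOOH, 4 Å MS, CH2Cl2, −20 °C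
Reagents that add atoms: tert-butyl hydroperoxide, CC(C)(C)OO
Why: Sharpless asymmetric epoxidation of an E-trisubstituted allylic alcohol; the L-tartrate catalyst delivers oxygen to the face that sets the future C10 carbinol centre, and the alkyne is inert to the titanium peroxide.

Step 2
Reactants: 2 [(2S,3S)-3-ethynyl-3-methyloxiran-2-yl]methanol
Product: 3 (R)-3-methylpent-4-yne-1,3-diol
Conditions: NaAlH2(OCH2CH2OMe)2, THF, −20 → 0 °C; aq. potassium sodium tartrate
Reagents that add atoms: none
Why: Directed reductive opening of a 2,3-epoxy alcohol, in which the alkoxy-aluminate delivers hydride to C2 so that the C–O bond at the quaternary carbon and its configuration are kept; the low temperature is meant to spare the propargylic alkyne from hydroalumination.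

Step 3
Reactants: 3 (R)-3-methylpent-4-yne-1,3-diol; 4 methyl 2-(acetoxymethyl)acrylate
Product: 6 (5R)-5-[(2R)-2-hydroxy-2-methylbut-3-yn-1-yl]-3-methylideneoxolan-2-one, via hydroxy ester 5 (not isolated)
Conditions: [Ir(cod)Cl]2 (2.5 mol %), (R)-SEGPHOS (5 mol %), 4-cyano-3-nitrobenzoic acid (10 mol %), Cs2CO3 (20 mol %), THF, 70 °C; then TsOH·H2O (cat.), rt
Reagents that add atoms: none
Why: Iridium-catalysed transfer-hydrogenative 2-(alkoxycarbonyl)allylation of a primary alcohol: the alcohol is dehydrogenated in situ, the aldehyde is allylated by the chiral π-allyliridium species under catalyst control (the ligand enantiomer is the one assigned to the C8 configuration shown), and hydroxy ester 5 lactonises; the tertiary alcohol cannot be dehydrogenated.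

Step 4
Reactants: 6 (5R)-5-[(2R)-2-hydroxy-2-methylbut-3-yn-1-yl]-3-methylideneoxolan-2-one
Product: 7 (5R)-3-methylidene-5-[(2R)-2-methyl-2-(triethylsilyloxy)but-3-yn-1-yl]oxolan-2-one
Conditions: Et3SiOTf, 2,6-lutidine, CH2Cl2, −78 → 0 °C
Reagents that add atoms: triethylsilyl trifluoromethanesulfonate, CC[Si](CC)(CC)OS(=O)(=O)C(F)(F)F
Why: Silyl triflate silylation of the tertiary alcohol; the C10 oxygen is blocked so that it cannot add in 5-exo fashion to the butenolide made in step 5, and it stays blocked until the last step.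

Step 5
Reactants: 7 (5R)-3-methylidene-5-[(2R)-2-methyl-2-(triethylsilyloxy)but-3-yn-1-yl]oxolan-2-one
Product: 9 (5S)-3-(bromomethyl)-5-[(2R)-2-methyl-2-(triethylsilyloxy)but-3-yn-1-yl]furan-2(5H)-one, via dibromide 8 (not isolated)
Conditions: Br2 (1.0 equiv), NaHCO3, CH2Cl2, −20 °C, dark; then i-Pr2NEt, 0 °C → rt
Reagents that add atoms: bromine, BrBr
Why: Bromine addition to the exocyclic enoate followed by E2 dehydrobromination toward the ring CH2 (bromination–dehydrobromination of an α-methylene lactone to a 3-(bromomethyl)butenolide); the 1,1-disubstituted alkene is expected to react ahead of the terminal alkyne, and the lactone carbinol centre is not touched.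

Step 6
Reactants: 10 3-methylfuran-2(5H)-one
Product: 12 (2Z)-4-hydroxy-2-methylbut-2-enal oxime, via lactol 11 (not isolated)
Conditions: i-Bu2AlH, CH2Cl2, −78 °C; aq. potassium sodium tartrate; then NH2OH·HCl, NaOAc, EtOH–H2O, 0 °C → rt
Reagents that add atoms: hydroxylamine hydrochloride, Cl.NO
Why: Partial reduction of the butenolide to its lactol and oxime formation from the ring-opened hydroxy enal; the Z geometry of the future C4=C5 bond is inherited from the five-membered ring.

Step 7
Reactants: 12 (2Z)-4-hydroxy-2-methylbut-2-enal oxime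
Product: 14 (2Z)-2-methyl-4-(triethylsilyloxy)but-2-enal oxime, via bis-silyl oxime 13 (not isolated)
Conditions: Et3SiCl (2.2 equiv), imidazole, CH2Cl2, 0 °C; then K2CO3 (cat.), MeOH, 0 °C, 10 min
Reagents that add atoms: chlorotriethylsilane, CC[Si](CC)(CC)Cl
Why: Exhaustive silylation followed by selective methanolysis of the labile O-silyl oxime leaves the primary silyl ether, which keeps the cis hydroxyl from trapping the nitrile oxide intramolecularly in step 8.

Step 8
Reactants: 14 (2Z)-2-methyl-4-(triethylsilyloxy)but-2-enal oxime (1.5 equiv); 9 (5S)-3-(bromomethyl)-5-[(2R)-2-methyl-2-(triethylsilyloxy)but-3-yn-1-yl]furan-2(5H)-one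
Product: 17 (5S)-3-(bromomethyl)-5-[(2R)-2-{3-[(2Z)-4-(triethylsilyloxy)but-2-en-2-yl]isoxazol-5-yl}-2-(triethylsilyloxy)propyl]furan-2(5H)-one, via hydroximoyl chloride 15 (not isolated), via nitrile oxide 16 (not isolated)
Conditions: N-chlorosuccinimide, pyridine (cat.), DMF, 0 °C → rt; then 9, KHCO3, EtOAc, rt
Reagents that add atoms: none
Why: Huisgen 1,3-dipolar cycloaddition of an in situ nitrile oxide to a terminal alkyne gives the 3,5-disubstituted isoxazole regioselectively (oxygen on C1, nitrile oxide carbon C3 bonded to C2); the terminal alkyne should react ahead of the trisubstituted butenolide alkene, and the heterogeneous bicarbonate base spares the allylic bromide.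

Step 9
Reactants: 17 bis-silylated isoxazole bromide
Product: 18 (5S)-3-(bromomethyl)-5-[(2R)-2-{3-[(2Z)-4-hydroxybut-2-en-2-yl]isoxazol-5-yl}-2-(triethylsilyloxy)propyl]furan-2(5H)-one
Conditions: PPTS (cat.), MeOH–CH2Cl2 (1:4), 0 °C
Reagents that add atoms: none
Why: Acid-catalysed methanolysis cleaves the unhindered primary triethylsilyl ether much faster than the tertiary one at C10.

Step 10
Reactants: 18 primary allylic alcohol
Product: 19 (2Z)-3-{5-[(2R)-1-[(2S)-4-(bromomethyl)-5-oxo-2,5-dihydrofuran-2-yl]-2-(triethylsilyloxy)propan-2-yl]isoxazol-3-yl}but-2-enal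
Conditions: MnO2, CH2Cl2, rt, dark
Reagents that add atoms: none
Why: Manganese dioxide oxidation of an allylic alcohol under neutral conditions, chosen to limit Z to E isomerisation of the enal and to spare the allylic bromide; the aldehyde is used at once.

Step 11
Reactants: 19 (Z)-enal allylic bromide
Product: 20 isoxazole-bridged macrocyclic alcohol (6R,7S,8S,10R)
Conditions: CrCl2 (6 equiv), THF, rt, slow addition of 19 (final 2 mM); aq. NH4Cl
Reagents that add atoms: none
Why: Nozaki–Hiyama allylation run in Barbier fashion: divalent chromium turns the allylic bromide into an allylchromium that adds through C7 (allylic transposition, which also creates the exocyclic C11=C13 methylene) to the C6 aldehyde in a chair-like transition state, attack on the face of C7 opposite the C9 substituent at C8 giving the 7,8-trans lactone and the ring-fixed E-type allyl geometry giving the anti C6/C7 relationship (6R), while the planar isoxazole and the Z-alkene hold the two ends within reach.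

Step 12
Reactants: 21 (E)-2-methylbut-2-en-1-ol
Product: 22 [(2R,3R)-2,3-dimethyloxiran-2-yl]methanol
Conditions: Ti(OiPr)4 (10 mol %), D-(−)-diethyl tartrate (12 mol %), t-BuOOH, 4 Å MS, CH2Cl2, −20 °C
Reagents that add atoms: tert-butyl hydroperoxide, CC(C)(C)OO
Why: Sharpless asymmetric epoxidation; the D-tartrate catalyst sets both epoxide carbons, which become the (2S,3R) centres of the side chain (the change of the C2 descriptor in step 13 is formal).

Step 13
Reactants: 22 [(2R,3R)-2,3-dimethyloxiran-2-yl]methanol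
Product: 23 (2S,3R)-2,3-dimethyloxirane-2-carboxylic acid
Conditions: TEMPO (cat.), PhI(OAc)2 (2.2 equiv), MeCN–H2O (1:1), 0 °C → rt
Reagents that add atoms: water, O
Why: Oxoammonium-mediated oxidation of the primary alcohol through the aldehyde hydrate to the acid, under conditions that leave the trisubstituted epoxide and both stereocentres untouched.

Step 14
Reactants: 20 isoxazole-bridged macrocyclic alcohol; 23 (2S,3R)-2,3-dimethyloxirane-2-carboxylic acid
Product: 25 isoxazole-bridged macrocyclic 6-O-[(2S,3R)-2,3-dimethyloxirane-2-carbonyl] ester (6R,7R,8S,10R), via mixed anhydride 24 (not isolated)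
Conditions: 2,4,6-Cl3C6H2COCl, Et3N, THF, rt; then 20, DMAP, toluene, rt
Reagents that add atoms: none
Why: Yamaguchi esterification: the mixed anhydride transfers the epoxy acyl group to the secondary C6 hydroxyl with retention at C6 and at both epoxide carbons, the tertiary C10 oxygen being silylated; once C6–O is acylated, only C10–O can later reach C3.

Step 15
Reactants: 25 isoxazole-bridged macrocyclic epoxy ester
Product: 28 target CNP0258430.2, via silyl enaminone 26 (not isolated), via hydroxy enaminone 27 (not isolated)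
Conditions: Mo(CO)6 (1.0 equiv), MeCN–H2O (10:1), 80 °C; then CF3CO2H, THF–H2O, 0 °C → rt
Reagents that add atoms: none
Why: Zerovalent molybdenum inserts into the weak N–O bond of the isoxazole and water supplies the hydrogens, so the 3,5-bridged bicycle opens to the ten-membered β-amino enone 26 (C1=O, C3–NH2, C4 already trans to C1 across C2=C3 as the furanone requires); the acid then removes the triethylsilyl group (27), protonates the vinylogous amide at C2 and lets the freed C10 hydroxyl attack the C3 iminium carbon across the ring, after which ammonia is expelled to leave the C2=C3 enol ether. The closest known chemistry is the conversion of 3,5-disubstituted isoxazoles bearing an α-hydroxyalkyl group into 3(2H)-furanones by reductive N–O cleavage and acid treatment. The furanone ring (O, C10, C1, C2, C3) closes by 5-exo-trig addition of oxygen to C3 followed by elimination, and no other ring is formed. No new stereocentre arises, and C10 keeps its configuration because only its O–Si and O–H bonds are touched. The step needs N–O cleavage in the presence of the epoxy ester, the exocyclic enoate and the C4=C5 alkene, for which the mild aqueous acetonitrile protocol is chosen, and it needs C10–O rather than C6–O to capture C3, which the C6 ester secures; hydrolysis of the enaminone to the 1,3-diketone would be harmless, since that diketone cyclodehydrates to the same furanone.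

Compound list
1 | (E)-3-methylpent-2-en-4-yn-1-ol | C#C/C(C)=C/CO | starting material
2 | [(2S,3S)-3-ethynyl-3-methyloxiran-2-yl]methanol | OC[C@H]1[C@@](C#C)(C)O1 | intermediate
3 | (R)-3-methylpent-4-yne-1,3-diol | OCC[C@@](C#C)(C)O | intermediate
4 | methyl 2-(acetoxymethyl)acrylate | C=C(COC(C)=O)C(=O)OC | starting material
5 | methyl (4R,6R)-4,6-dihydroxy-6-methyl-2-methylideneoct-7-ynoate | C=C(C[C@@H](O)C[C@@](C#C)(C)O)C(=O)OC | intermediate
6 | (5R)-5-[(2R)-2-hydroxy-2-methylbut-3-yn-1-yl]-3-methylideneoxolan-2-one | O=C1O[C@@H](C[C@@](C#C)(C)O)CC1=C | intermediate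
7 | (5R)-3-methylidene-5-[(2R)-2-methyl-2-(triethylsilyloxy)but-3-yn-1-yl]oxolan-2-one | O=C1O[C@@H](C[C@@](C#C)(C)O[Si](CC)(CC)CC)CC1=C | intermediate
8 | 3-bromo-3-(bromomethyl) lactone from 7 (both epimers at the brominated ring carbon, other centres as in 7) | O=C1O[C@@H](C[C@@](C#C)(C)O[Si](CC)(CC)CC)CC1(Br)CBr | intermediate
9 | (5S)-3-(bromomethyl)-5-[(2R)-2-methyl-2-(triethylsilyloxy)but-3-yn-1-yl]furan-2(5H)-one | O=C1O[C@@H](C[C@@](C#C)(C)O[Si](CC)(CC)CC)C=C1CBr | intermediate
10 | 3-methylfuran-2(5H)-one | CC1=CCOC1=O | starting material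
11 | 3-methyl-2,5-dihydrofuran-2-ol | CC1=CCOC1O | intermediate
12 | (2Z)-4-hydroxy-2-methylbut-2-enal oxime | ON=C/C(C)=C\CO | intermediate
13 | (2Z)-2-methyl-4-(triethylsilyloxy)but-2-enal O-(triethylsilyl)oxime | CC[Si](CC)(CC)ON=C/C(C)=C\CO[Si](CC)(CC)CC | intermediate
14 | (2Z)-2-methyl-4-(triethylsilyloxy)but-2-enal oxime | ON=C/C(C)=C\CO[Si](CC)(CC)CC | intermediate
15 | (2Z)-N-hydroxy-2-methyl-4-(triethylsilyloxy)but-2-enimidoyl chloride | ON=C(Cl)/C(C)=C\CO[Si](CC)(CC)CC | intermediate
16 | (2Z)-2-methyl-4-(triethylsilyloxy)but-2-enenitrile oxide | [O-][N+]#C/C(C)=C\CO[Si](CC)(CC)CC | intermediate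
17 | (5S)-3-(bromomethyl)-5-[(2R)-2-{3-[(2Z)-4-(triethylsilyloxy)but-2-en-2-yl]isoxazol-5-yl}-2-(triethylsilyloxy)propyl]furan-2(5H)-one | O=C1O[C@@H](C[C@@](c2cc(/C(C)=C\CO[Si](CC)(CC)CC)no2)(C)O[Si](CC)(CC)CC)C=C1CBr | intermediate
18 | (5S)-3-(bromomethyl)-5-[(2R)-2-{3-[(2Z)-4-hydroxybut-2-en-2-yl]isoxazol-5-yl}-2-(triethylsilyloxy)propyl]furan-2(5H)-one | O=C1O[C@@H](C[C@@](c2cc(/C(C)=C\CO)no2)(C)O[Si](CC)(CC)CC)C=C1CBr | intermediate
19 | (2Z)-3-{5-[(2R)-1-[(2S)-4-(bromomethyl)-5-oxo-2,5-dihydrofuran-2-yl]-2-(triethylsilyloxy)propan-2-yl]isoxazol-3-yl}but-2-enal | O=C1O[C@@H](C[C@@](c2cc(/C(C)=C\C=O)no2)(C)O[Si](CC)(CC)CC)C=C1CBr | intermediate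
20 | isoxazole-bridged macrocyclic alcohol: ten-membered carbocycle C1–C10 in which C1, C2, C3 are C5, C4, C3 of an isoxazole (O on C1, N on C3), 4Z-alkene, 6-OH, 10-OSiEt3, trans-fused 8,12-α-methylene lactone; (6R,7S,8S,10R), C7 being S by priority only | C=C1C(=O)O[C@H]2C[C@@](C)(O[Si](CC)(CC)CC)c3cc(no3)/C(C)=C\[C@@H](O)[C@H]12 | intermediate
21 | (E)-2-methylbut-2-en-1-ol | C/C=C(\C)CO | starting material
22 | [(2R,3R)-2,3-dimethyloxiran-2-yl]methanol | OC[C@@]1(C)O[C@@H]1C | intermediate
23 | (2S,3R)-2,3-dimethyloxirane-2-carboxylic acid | OC(=O)[C@@]1(C)O[C@@H]1C | intermediate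
24 | (2S,3R)-2,3-dimethyloxirane-2-carboxylic 2,4,6-trichlorobenzoic anhydride | O=C(OC(=O)[C@@]1(C)O[C@@H]1C)c1c(Cl)cc(Cl)cc1Cl | intermediate
25 | 6-O-[(2S,3R)-2,3-dimethyloxirane-2-carbonyl] ester of 20; (6R,7R,8S,10R) | C=C1C(=O)O[C@H]2C[C@@](C)(O[Si](CC)(CC)CC)c3cc(no3)/C(C)=C\[C@@H](OC(=O)[C@@]4(C)O[C@@H]4C)[C@H]12 | intermediate
26 | ten-membered 3-amino-1-oxo-2-ene (β-amino enone) with 10-OSiEt3, from N–O cleavage of 25; other centres as in 25 | C=C1C(=O)O[C@H]2C[C@@](C)(O[Si](CC)(CC)CC)C(=O)C=C(N)/C(C)=C\[C@@H](OC(=O)[C@@]3(C)O[C@@H]3C)[C@H]12 | intermediate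
27 | 10-hydroxy β-amino enone from desilylation of 26 | C=C1C(=O)O[C@H]2C[C@@](C)(O)C(=O)C=C(N)/C(C)=C\[C@@H](OC(=O)[C@@]3(C)O[C@@H]3C)[C@H]12 | intermediate
28 | CNP0258430.2; (6R,7R,8S,10R), side chain (2S,3R) | C=C1C(=O)O[C@H]2C[C@@]3(C)OC(=CC3=O)/C(C)=C\[C@@H](OC(=O)[C@@]3(C)O[C@@H]3C)[C@H]12 | target

Total step count: 15. Longest linear sequence: 11 steps (steps 1–5, 8–11, 14 and 15, from 1 to 28).

Steps most likely to fail, with fallbacks

Step 11. Intermolecular allylation may compete with closure of the ring around the rigid 3,5-bridged isoxazole, and the allyl unit may be delivered to the wrong face of the aldehyde in the constrained transition state, which would set C6 wrongly. The fallback sets out from 19: the cyclisation is run as before, the 6-epimeric macrocyclic alcohol F1 is isolated, and the centre is corrected while the ester is made. A Mitsunobu reaction of F1 with acid 23 (PPh3, diisopropyl azodicarboxylate, toluene, 0 °C) forms the C6–O bond with inversion and comes back to the route at 25, replacing step 14.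

Step 15. The zerovalent molybdenum may take the oxygen of the epoxy ester (deoxygenation to the unsaturated ester), or the acid stage may open the epoxide, while the N–O bond is being cut. The fallback sets out from 20 and performs the ring switch before the side chain is attached. The C6 hydroxyl is silylated (t-BuMe2SiOTf, 2,6-lutidine, CH2Cl2, −78 °C) to the macrocyclic bis-silyl ether F2. Mo(CO)6 in MeCN–H2O at 80 °C and then CF3CO2H in THF–H2O take F2 through the silyl enaminone F3 and the 10-hydroxy enaminone F4 to the 6-O-silyl furanone F5, C6–O staying blocked during the transannular closure. HF·pyridine in THF frees the furanone alcohol F6, which is acylated with mixed anhydride 24 (from 23, DMAP, toluene) to come back to the route at 28.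

Step 3. The terminal alkyne may bind to the iridium hydride or be hydrometalated by it, which would stop the hydrogen-transfer cycle. The fallback sets out from 3 and masks the alkyne. EtMgBr (3.2 equiv) and Me3SiCl (3.2 equiv) in THF give the tris(trimethylsilyl) compound F7, whose two O–Si bonds are hydrolysed on work-up with aqueous citric acid to leave the C-silyl diol F8. Allylation of F8 with 4 under the conditions of step 3 gives, through the hydroxy ester F9, the silylalkyne lactone F10. Bu4NF buffered with AcOH in THF at 0 °C removes the C-silyl group and comes back to the route at 6.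

Further compounds
F1 | step 11 | 6-epimer of macrocyclic alcohol 20 (6S,7S,8S,10R) | C=C1C(=O)O[C@H]2C[C@@](C)(O[Si](CC)(CC)CC)c3cc(no3)/C(C)=C\[C@H](O)[C@H]12
F2 | step 15 | 6-O-(tert-butyldimethylsilyl) ether of 20 | C=C1C(=O)O[C@H]2C[C@@](C)(O[Si](CC)(CC)CC)c3cc(no3)/C(C)=C\[C@@H](O[Si](C)(C)C(C)(C)C)[C@H]12
F3 | step 15 | β-amino enone from N–O cleavage of F2 (10-OSiEt3, 6-OSi-t-BuMe2) | C=C1C(=O)O[C@H]2C[C@@](C)(O[Si](CC)(CC)CC)C(=O)C=C(N)/C(C)=C\[C@@H](O[Si](C)(C)C(C)(C)C)[C@H]12
F4 | step 15 | 10-hydroxy β-amino enone from F3 (6-OSi-t-BuMe2) | C=C1C(=O)O[C@H]2C[C@@](C)(O)C(=O)C=C(N)/C(C)=C\[C@@H](O[Si](C)(C)C(C)(C)C)[C@H]12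
F5 | step 15 | 6-O-(tert-butyldimethylsilyl) furanone (target skeleton without the acyl group) | C=C1C(=O)O[C@H]2C[C@@]3(C)OC(=CC3=O)/C(C)=C\[C@@H](O[Si](C)(C)C(C)(C)C)[C@H]12
F6 | step 15 | 6-hydroxy furanone (deacyl target) | C=C1C(=O)O[C@H]2C[C@@]3(C)OC(=CC3=O)/C(C)=C\[C@@H](O)[C@H]12
F7 | step 3 | (R)-3-methyl-1,3-bis(trimethylsilyloxy)-5-(trimethylsilyl)pent-4-yne | C[Si](C)(C)OCC[C@@](C#C[Si](C)(C)C)(C)O[Si](C)(C)C
F8 | step 3 | (R)-3-methyl-5-(trimethylsilyl)pent-4-yne-1,3-diol | OCC[C@@](C#C[Si](C)(C)C)(C)O
F9 | step 3 | methyl (4R,6R)-4,6-dihydroxy-6-methyl-2-methylidene-8-(trimethylsilyl)oct-7-ynoate | C=C(C[C@@H](O)C[C@@](C#C[Si](C)(C)C)(C)O)C(=O)OC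
F10 | step 3 | (5R)-5-[(2R)-2-hydroxy-2-methyl-4-(trimethylsilyl)but-3-yn-1-yl]-3-methylideneoxolan-2-one | O=C1O[C@@H](C[C@@](C#C[Si](C)(C)C)(C)O)CC1=C
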